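**Retrosynthetic overview**

Atom labels: O1, C2 (CH3), C3 (C10H2OH), C4 (C8H2-C9O2R), C5 (CO2Me), C6. The strategy rests on the two neighbouring arms of dihydropyran ring A, C10 on C3 and C8-C9 on C4. Joined at C9-C10 they form cyclopentenone ring B (C3=C10-C9(=O)-C8-C4), fused on the C3-C4 bond.
21 => benzyl ethers off, C10 aldehyde reduced, C3 equilibrated, C9 acid esterified with protected hydroxytyrosol => formyl acid 15 => ring B cut at C9-C10 (ozonolysis of the C9=C10 silyl enol ether 12, made by 1,4-hydrosilylation) => bicyclic enone 11.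
11 => intramolecular Pauson-Khand reaction of dienyne 9. Ring A closes first (C3-C4) and ring B directly after (C8-C9, C9-C10), in one operation. C2 is bought, C4 is induced by C2, and C3 is set last under thermodynamic control.
9 => oxa-Michael addition of silyl-capped (S)-butynol 1 to methyl propiolate 2, α-iodination, Negishi vinylation, desilylation.

Key step: step 5

Assumption: hydride delivery in step 6 is drawn on the H4 face (cis ring fusion); delivery on the other face would give the C3 configuration of 19 directly, and step 10 levels both outcomes.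

**Step 1**
Reactants: 1 (S)-4-(trimethylsilyl)but-3-yn-2-ol; 2 methyl propiolate
Product: 3 methyl (E)-3-{[(2S)-4-(trimethylsilyl)but-3-yn-2-yl]oxy}prop-2-enoate
Conditions: DABCO (10 mol %), CH2Cl2, 0 °C to rt
Reagents that add atoms: none
Why: Amine-catalysed oxa-Michael addition of a secondary propargylic alcohol to an alkynoate is a standard entry to (E)-3-alkoxyacrylates, it does not touch the C2 stereocentre, and the silyl cap stays on the alkyne so that steps 2 and 3 meet no acidic alkyne C-H.

**Step 2**
Reactants: 3
Product: 5 methyl (Z)-2-iodo-3-{[(2S)-4-(trimethylsilyl)but-3-yn-2-yl]oxy}prop-2-enoate, via iodoacetate adduct 4 (not isolated)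
Conditions: NIS (1.05 equiv), AcOH (2 equiv), CH2Cl2, rt, dark; then Et3N (3 equiv), 0 °C to rt
Reagents that add atoms: N-iodosuccinimide, O=C1CCC(=O)N1I
Why: Iodoacetoxylation of the enol ether (iodine at the nucleophilic C5, acetate at C6) followed by base-induced loss of acetic acid is the established α-iodination of 3-alkoxyacrylates and gives the Z iodide, with iodine cis to O1 and the ester trans to it, while a silyl alkyne is inert to NIS when no silver or fluoride is present.

**Step 3**
Reactants: 5; 6 vinylmagnesium bromide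
Product: 8 methyl (E)-2-({[(2S)-4-(trimethylsilyl)but-3-yn-2-yl]oxy}methylidene)but-3-enoate, via vinylzinc bromide 7 (not isolated)
Conditions: 6 (1.5 equiv), ZnBr2 (1.6 equiv), THF, 0 °C; then 5, Pd(dppf)Cl2 (3 mol %), THF, 0 °C to rt
Reagents that add atoms: none
Why: Negishi coupling proceeds with retention at C5, so vinyl and O1 stay cis (the E descriptor, because CO2Me outranks vinyl), and zinc is preferred to boron or tin because its fast transmetalation to the alkenylpalladium, which dppf keeps coordinatively saturated, should outrun the 5-exo-dig carbopalladation of the alkyne that sits cis to palladium across O1-C2.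

**Step 4**
Reactants: 8
Product: 9 methyl (E)-2-{[(2S)-but-3-yn-2-yloxy]methylidene}but-3-enoate
Conditions: TBAF (1.1 equiv), AcOH (1.2 equiv), THF, 0 °C
Reagents that add atoms: none
Why: Fluoride-induced protodesilylation of an alkynylsilane is buffered with acetic acid and run without alcohol solvent, so that no alkoxide can exchange the O1 substituent at C6 by addition-elimination or isomerise the diene.

**Step 5**
Reactants: 9
Product: 11 methyl (1S,4aS)-1-methyl-6-oxo-1,4a,5,6-tetrahydrocyclopenta[c]pyran-4-carboxylate, via hexacarbonyldicobalt complex 10 (not isolated)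
Conditions: Co2(CO)8 (1.1 equiv), CH2Cl2, rt, 2 h; then NMO (8 equiv, in portions), 0 °C to rt; chromatographic removal of the C4 epimer
Reagents that add atoms: dicobalt octacarbonyl, O=C=[Co](=C=O)(=C=O)(=C=O)[Co](=C=O)(=C=O)(=C=O)=C=O
Why: Proposed new method: the alkyne forms its Co2(CO)6 complex 10, NMO oxidises off one CO, the C4=C8 vinyl group binds at the free site and inserts into the Co-C3 bond, and CO insertion with reductive elimination releases the enone; the closest known reaction is the N-oxide-promoted intramolecular Pauson-Khand reaction of oxygen-tethered 1,7-enynes to bicyclo[4.3.0]nonenones, whereas a 3-alkoxyacrylate tether and an ene partner that is the far end of a 2-carboxy diene have not been tried. Ring A closes by 6-exo migratory insertion (C3-C4), helped by the planar O1-C6=C5 unit that leaves C2 as the only sp3 tether atom, and ring B closes by carbonylative [2+2+1] closure (C8-C9 and C9-C10). Site selectivity is fixed by the tether, since engaging C5=C6 would need a four-membered ring and a [4+2] mode would need a bridgehead alkene. C4 is the only new stereocentre and is controlled by C2: C8 must lie pseudoequatorial to reach cobalt, H4 is then pseudoaxial, and the wanted isomer carries the C2 methyl pseudoaxial on the same (exo) face, where it escapes the eclipsing contact with the cobalt-bearing C10 that a pseudoequatorial methyl meets, in line with the exo preference of propargylic substituents in cobalt enyne cyclisations. With a terminal alkyne this bias should be modest, so the C4 epimer is to be removed at this stage. Complexation and the low temperature also keep the propargyl vinyl ether from its [3,3] rearrangement and, with no acid present, from ionising at C2.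

**Step 6**
Reactants: 11
Product: 12 methyl (1S,4aS,7aS)-6-{[dimethyl(phenyl)silyl]oxy}-1-methyl-1,4a,5,7a-tetrahydrocyclopenta[c]pyran-4-carboxylate
Conditions: [(Ph3P)CuH]6 (1 mol %), PhMe2SiH (1.5 equiv), toluene, 0 °C to rt
Reagents that add atoms: dimethyl(phenyl)silane, C[SiH](C)c1ccccc1
Why: Copper hydride 1,4-hydrosilylation puts hydride on C3 and silicon on the C9 oxygen, so the enol ether can only be C9=C10 and the bond to be cut is marked regiospecifically, the enone should react far faster than the donor-substituted C5=C6 acrylate, and hydride is drawn on the H4 face to give the less strained cis fusion, a provisional C3 configuration that step 10 resets.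

**Step 7**
Reactants: 12
Product: 15 2-[(2S,3R,4S)-3-formyl-5-(methoxycarbonyl)-2-methyl-3,4-dihydro-2H-pyran-4-yl]acetic acid, via methoxy hydroperoxide 13 (not isolated), via silyl ester aldehyde 14 (not isolated)
Conditions: O3 (1 equiv, Sudan Red 7B end point), CH2Cl2-MeOH 9:1, -78 °C; Me2S, -78 °C to rt; aqueous pH 4 buffer work-up
Reagents that add atoms: ozone, [O-][O+]=O
Why: Ozonolysis (Criegee mechanism) of the electron-rich silyl enol ether, titrated against a dye so that the push-pull C5=C6 bond is spared, turns C9 into the silyl ester and C10 into a carbonyl oxide that methanol traps, and sulfide reduction with mild hydrolysis then gives the formyl acid with C2, C3 and C4 unchanged.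

**Step 8**
Reactants: 16 hydroxytyrosol
Product: 17 2-[3,4-bis(benzyloxy)phenyl]ethanol
Conditions: BnBr (2.2 equiv), K2CO3 (2.5 equiv), acetone, reflux
Reagents that add atoms: benzyl bromide, BrCc1ccccc1
Why: Williamson etherification with a carbonate base alkylates only the two acidic phenols and leaves the aliphatic alcohol free for the esterification.

**Step 9**
Reactants: 15; 17
Product: 18 methyl (2S,3R,4S)-4-(2-{2-[3,4-bis(benzyloxy)phenyl]ethoxy}-2-oxoethyl)-3-formyl-2-methyl-3,4-dihydro-2H-pyran-5-carboxylate
Conditions: PPh3 (1.3 equiv), DIAD (1.3 equiv, added last), THF, 0 °C to rt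
Reagents that add atoms: none
Why: Mitsunobu esterification alkylates the carboxylate with the activated primary alcohol under essentially neutral conditions, which spares the enolisable 3-alkoxy aldehyde from amine bases and acyl-transfer catalysts and cannot give a pseudo-ester from a lactol tautomer.

**Step 10**
Reactants: 18
Product: 19 methyl (2S,3S,4S)-4-(2-{2-[3,4-bis(benzyloxy)phenyl]ethoxy}-2-oxoethyl)-3-formyl-2-methyl-3,4-dihydro-2H-pyran-5-carboxylate
Conditions: DBU (10 mol %), CH2Cl2, 0 °C to rt; AcOH quench
Reagents that add atoms: none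
Why: Base-catalysed epimerisation of the aldehyde through its enolate sets C3 under thermodynamic control: in the half-chair with the C4 arm pseudoaxial (away from the C5 ester) and the C2 methyl equatorial, an axial formyl group has no 1,3-diaxial partner (O1 and sp2 C5) and lies anti to the arm, whereas the 3R epimer is gauche to both neighbours, and any reversible opening of O1-C2 by elimination should drain into the same isomer because C4 is untouched.

**Step 11**
Reactants: 19
Product: 20 methyl (2S,3R,4S)-4-(2-{2-[3,4-bis(benzyloxy)phenyl]ethoxy}-2-oxoethyl)-3-(hydroxymethyl)-2-methyl-3,4-dihydro-2H-pyran-5-carboxylate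
Conditions: NaBH4 (1 equiv), THF-MeOH, -40 °C; AcOH quench
Reagents that add atoms: none
Why: Chemoselective borohydride reduction of the aldehyde beside both esters is run cold and quenched with acid so that the C10 alkoxide, held trans-diaxial to the arm, does not lactonise onto C9 and expel the phenethyl alcohol (the descriptor at C3 changes from S to R only because CH2OH ranks below C2).

**Step 12**
Reactants: 20
Product: 21 methyl (2S,3R,4S)-4-{2-[2-(3,4-dihydroxyphenyl)ethoxy]-2-oxoethyl}-3-(hydroxymethyl)-2-methyl-3,4-dihydro-2H-pyran-5-carboxylate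
Conditions: H2 (1 atm), 10% Pd/C, EtOAc, rt
Reagents that add atoms: none
Why: Hydrogenolysis of the two aryl benzyl ethers under neutral conditions, to which the trisubstituted push-pull C5=C6 bond, the esters and the primary alcohol should be inert, frees the catechol without acid or base that could trigger lactonisation.

**Compound list**

1 | (S)-4-(trimethylsilyl)but-3-yn-2-ol | C[Si](C)(C)C#C[C@H](C)O | starting material
2 | methyl propiolate | C#CC(=O)OC | starting material
3 | methyl (E)-3-{[(2S)-4-(trimethylsilyl)but-3-yn-2-yl]oxy}prop-2-enoate | C[Si](C)(C)C#C[C@H](C)O/C=C/C(=O)OC | intermediate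
4 | methyl 3-acetoxy-2-iodo-3-{[(2S)-4-(trimethylsilyl)but-3-yn-2-yl]oxy}propanoate (mixture at C5 and C6) | C[Si](C)(C)C#C[C@H](C)OC(OC(C)=O)C(I)C(=O)OC | intermediate
5 | methyl (Z)-2-iodo-3-{[(2S)-4-(trimethylsilyl)but-3-yn-2-yl]oxy}prop-2-enoate | C[Si](C)(C)C#C[C@H](C)O/C=C(\I)C(=O)OC | intermediate
6 | vinylmagnesium bromide | C=C[Mg]Br | starting material
7 | vinylzinc bromide | C=C[Zn]Br | intermediate
8 | methyl (E)-2-({[(2S)-4-(trimethylsilyl)but-3-yn-2-yl]oxy}methylidene)but-3-enoate | C[Si](C)(C)C#C[C@H](C)O/C=C(\C=C)C(=O)OC | intermediate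
9 | methyl (E)-2-{[(2S)-but-3-yn-2-yloxy]methylidene}but-3-enoate | C#C[C@H](C)O/C=C(\C=C)C(=O)OC | intermediate
10 | hexacarbonyldicobalt (Co-Co) complex of the alkyne of 9 | [CH]12[Co]3(=C=O)(=C=O)(=C=O)[Co]1(=C=O)(=C=O)(=C=O)C23[C@H](C)O/C=C(\C=C)C(=O)OC | intermediate
11 | methyl (1S,4aS)-1-methyl-6-oxo-1,4a,5,6-tetrahydrocyclopenta[c]pyran-4-carboxylate | COC(=O)C1=CO[C@@H](C)C2=CC(=O)C[C@H]12 | intermediate
12 | methyl (1S,4aS,7aS)-6-{[dimethyl(phenyl)silyl]oxy}-1-methyl-1,4a,5,7a-tetrahydrocyclopenta[c]pyran-4-carboxylate | COC(=O)C1=CO[C@@H](C)[C@@H]2C=C(O[Si](C)(C)c3ccccc3)C[C@H]12 | intermediate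
13 | dimethyl(phenyl)silyl 2-{(2S,3R,4S)-3-[hydroperoxy(methoxy)methyl]-5-(methoxycarbonyl)-2-methyl-3,4-dihydro-2H-pyran-4-yl}acetate (mixture at the peroxyacetal carbon) | COC(=O)C1=CO[C@@H](C)[C@H](C(OC)OO)[C@@H]1CC(=O)O[Si](C)(C)c1ccccc1 | intermediate
14 | dimethyl(phenyl)silyl 2-[(2S,3R,4S)-3-formyl-5-(methoxycarbonyl)-2-methyl-3,4-dihydro-2H-pyran-4-yl]acetate | COC(=O)C1=CO[C@@H](C)[C@H](C=O)[C@@H]1CC(=O)O[Si](C)(C)c1ccccc1 | intermediate
15 | 2-[(2S,3R,4S)-3-formyl-5-(methoxycarbonyl)-2-methyl-3,4-dihydro-2H-pyran-4-yl]acetic acid | COC(=O)C1=CO[C@@H](C)[C@H](C=O)[C@@H]1CC(=O)O | intermediate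
16 | hydroxytyrosol | OCCc1ccc(O)c(O)c1 | starting material
17 | 2-[3,4-bis(benzyloxy)phenyl]ethanol | OCCc1ccc(OCc2ccccc2)c(OCc2ccccc2)c1 | intermediate
18 | methyl (2S,3R,4S)-4-(2-{2-[3,4-bis(benzyloxy)phenyl]ethoxy}-2-oxoethyl)-3-formyl-2-methyl-3,4-dihydro-2H-pyran-5-carboxylate | COC(=O)C1=CO[C@@H](C)[C@H](C=O)[C@@H]1CC(=O)OCCc1ccc(OCc2ccccc2)c(OCc2ccccc2)c1 | intermediate
19 | methyl (2S,3S,4S)-4-(2-{2-[3,4-bis(benzyloxy)phenyl]ethoxy}-2-oxoethyl)-3-formyl-2-methyl-3,4-dihydro-2H-pyran-5-carboxylate | COC(=O)C1=CO[C@@H](C)[C@@H](C=O)[C@@H]1CC(=O)OCCc1ccc(OCc2ccccc2)c(OCc2ccccc2)c1 | intermediate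
20 | methyl (2S,3R,4S)-4-(2-{2-[3,4-bis(benzyloxy)phenyl]ethoxy}-2-oxoethyl)-3-(hydroxymethyl)-2-methyl-3,4-dihydro-2H-pyran-5-carboxylate | COC(=O)C1=CO[C@@H](C)[C@@H](CO)[C@@H]1CC(=O)OCCc1ccc(OCc2ccccc2)c(OCc2ccccc2)c1 | intermediate
21 | methyl (2S,3R,4S)-4-{2-[2-(3,4-dihydroxyphenyl)ethoxy]-2-oxoethyl}-3-(hydroxymethyl)-2-methyl-3,4-dihydro-2H-pyran-5-carboxylate | COC(=O)C1=CO[C@@H](C)[C@@H](CO)[C@@H]1CC(=O)OCCc1ccc(O)c(O)c1 | target

Total step count: 12. Longest linear sequence: 11 (steps 1 to 7 and 9 to 12).

**Steps most likely to fail**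

1. Step 5 (the labelled step).
- What may go wrong: the whole diene may chelate cobalt, the metal may be lost before insertion, the six-membered ring may close slowly, and facial selectivity at C4 may be poor.
- Fallback (known chemistry): the C3-C4 bond is made by a sulfanyl-radical addition-cyclisation onto an acrylate arm instead of by carbonylative cycloaddition. It sets out from iodide 5 and alcohol 17. Alcohol 17 is esterified (EDC, DMAP) with (E)-3-(tributylstannyl)acrylic acid to the stannyl acrylate F1. F1 and 5 are joined without palladium by Cu(O2CC4H3S) (copper 2-thiophenecarboxylate) in NMP; this stannane-iodide coupling has no alkenylpalladium that could carbopalladate the alkyne, and it gives the silyl dienoate F2. Buffered TBAF as in step 4 gives the terminal alkyne F3. Slow addition of PhSH with Et3B and air at rt adds the sulfanyl radical to C10, and the C3 vinyl radical closes 6-exo onto C4, the β-carbon of the enoate, to the vinyl sulfide F4 (C4 epimers to be separated). HgCl2 and CaCO3 in aqueous MeCN hydrolyse F4 to the aldehyde. This comes back to the route at 18, as a C3 mixture that step 10 levels.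

2. Step 10.
- What may go wrong: the equilibrium may stop short of the 3S side, and β-elimination across C3-C2 may open ring A and erode C2.
- Fallback: C3 is set kinetically in the bicycle under ligand control instead of thermodynamically in the monocycle, using the asymmetric copper hydride conjugate reduction known for 3-substituted cyclopentenones. It sets out from enone 11. CuCl, NaOt-Bu and the enantiomer of DTBM-SEGPHOS matched to the face opposite H4, with PhMe2SiH in toluene, should give the trans-fused silyl enol ether F5. Ozonolysis as in step 7 gives elenolic acid F6. Mitsunobu esterification with 17 as in step 9 comes back to the route at 19, so no epimerisation is needed.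

3. Step 7.
- What may go wrong: ozone may also attack C5=C6, and the aldehyde may be over-oxidised.
- Fallback: the C9-C10 bond is cut in two milder known operations. It sets out from 12. Rubottom oxidation (dimethyldioxirane, acetone-CH2Cl2, -78 to 0 °C) selects the silyl enol ether and gives, after loss of the silyl group on mild acid work-up, the α-hydroxy ketone F7. NaIO4 in aqueous THF cleaves F7 between C9 and C10 and comes back to the route at 15.

**Further compounds**

F1 | step 5 | 2-[3,4-bis(benzyloxy)phenyl]ethyl (E)-3-(tributylstannyl)prop-2-enoate | CCCC[Sn](CCCC)(CCCC)/C=C/C(=O)OCCc1ccc(OCc2ccccc2)c(OCc2ccccc2)c1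
F2 | step 5 | 1-{2-[3,4-bis(benzyloxy)phenyl]ethyl} 5-methyl (2E,4E)-4-({[(2S)-4-(trimethylsilyl)but-3-yn-2-yl]oxy}methylidene)pent-2-enedioate | C[Si](C)(C)C#C[C@H](C)O/C=C(\C=C\C(=O)OCCc1ccc(OCc2ccccc2)c(OCc2ccccc2)c1)C(=O)OC
F3 | step 5 | 1-{2-[3,4-bis(benzyloxy)phenyl]ethyl} 5-methyl (2E,4E)-4-{[(2S)-but-3-yn-2-yloxy]methylidene}pent-2-enedioate | C#C[C@H](C)O/C=C(\C=C\C(=O)OCCc1ccc(OCc2ccccc2)c(OCc2ccccc2)c1)C(=O)OC
F4 | step 5 | methyl (2S,4R)-4-(2-{2-[3,4-bis(benzyloxy)phenyl]ethoxy}-2-oxoethyl)-2-methyl-3-[(phenylsulfanyl)methylidene]-3,4-dihydro-2H-pyran-5-carboxylate (E/Z mixture) | COC(=O)C1=CO[C@@H](C)C(=CSc2ccccc2)[C@@H]1CC(=O)OCCc1ccc(OCc2ccccc2)c(OCc2ccccc2)c1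
F5 | step 10 | methyl (1S,4aS,7aR)-6-{[dimethyl(phenyl)silyl]oxy}-1-methyl-1,4a,5,7a-tetrahydrocyclopenta[c]pyran-4-carboxylate | COC(=O)C1=CO[C@@H](C)[C@H]2C=C(O[Si](C)(C)c3ccccc3)C[C@H]12
F6 | step 10 | elenolic acid, 2-[(2S,3S,4S)-3-formyl-5-(methoxycarbonyl)-2-methyl-3,4-dihydro-2H-pyran-4-yl]acetic acid | COC(=O)C1=CO[C@@H](C)[C@@H](C=O)[C@@H]1CC(=O)O
F7 | step 7 | methyl (1S,4aS,7aS)-7-hydroxy-1-methyl-6-oxo-1,4a,5,6,7,7a-hexahydrocyclopenta[c]pyran-4-carboxylate (both C7 epimers) | COC(=O)C1=CO[C@@H](C)[C@@H]2C(O)C(=O)C[C@H]12
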